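**Plan**

- Decalin numbering: ring A = C1–C5 + C10, ring B = C5–C10, C11 = the OCH2 carbon on C9. The retrosynthesis cuts O–C11 (aryl ether), then C9–C11, then re-adds a formyl group at C6 and cuts C5–C10 and C6–C7 together.
- Feature used: rings A and B share C5–C10 with H5 trans to the C10 methyl. With the olefin moved to C8=C9 beside quaternary C10, ring B is the [4+2] adduct of a C7–C10 diene and a C5=C6 enal held by the C1–C4 tether.
- Forward: a C15 trienal is built linearly (Grignard addition, Johnson–Claisen for the (E)-C9=C10 olefin, ester aldol for quaternary C4, Wittig for the enal). Olefin metathesis is avoided because it would ring-close onto the diene. One amine-catalysed intramolecular Diels–Alder reaction then closes ring B (cycloadduct ring) and ring A (tether ring).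
- Stereochemistry: C5 and C10 come from the catalyst-shielded iminium face and the endo transition state; C3 from equatorial hydride attack (axial OH).
- C9 is set by relay: SeO2 places a hydroxyl on C7 anti to the C10 methyl, and a suprafacial Wittig–Still [2,3] shift carries CH2OH to C9 on that face and fixes the olefin at C7=C8. An intermolecular formaldehyde ene reaction was not used because it would be expected to favour the exocyclic olefin.
- The activating formyl group is removed by decarbonylation right after the cycloaddition; scopoletin is attached last by a Mitsunobu reaction.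

Key step: step 8

Assumption: the face selectivity of the imidazolidinone is taken from the usual model (benzyl group covering one face of the (E)-iminium ion), which assigns the (2R,5R) catalyst to the (5S,10S) adduct; if the sense were opposite for this substrate, the (2S,5S) salt would be used with no other change.

**Route**

Step 1
Reactants: 1 methacrolein; 2 isopropenylmagnesium bromide
Product: 3 2,4-dimethylpenta-1,4-dien-3-ol
Conditions: THF, −78 → 0 °C; aq. NH4Cl
Reagents that add atoms: none
Why: Grignard 1,2-addition to the enal should give the bis-allylic alcohol; the two alkenyl groups are identical, so no stereocentre arises.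

Step 2
Reactants: 3 2,4-dimethylpenta-1,4-dien-3-ol; 4 triethyl orthoacetate
Product: 6 ethyl (4E)-4,6-dimethylhepta-4,6-dienoate, via mixed ketene acetal 5 (not isolated)
Conditions: EtCO2H (cat.), neat, 140 °C, EtOH distilled off
Reagents that add atoms: none
Why: Johnson–Claisen rearrangement through a chair transition state with the isopropenyl group equatorial (the axial alternative suffers a 1,3-diaxial clash with the ethoxy group) should deliver C1–C3 and the (E)-trisubstituted olefin that becomes C9=C10.

Step 3
Reactants: 6 ethyl (4E)-4,6-dimethylhepta-4,6-dienoate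
Product: 7 (4E)-4,6-dimethylhepta-4,6-dienal
Conditions: i-Bu2AlH (1.05 equiv), CH2Cl2, −78 °C; aq. potassium sodium tartrate
Reagents that add atoms: none
Why: Partial ester reduction with i-Bu2AlH should stop at the aluminium hemiacetal at low temperature and give the aldehyde on work-up, the diene being inert to the hydride.

Step 4
Reactants: 7 (4E)-4,6-dimethylhepta-4,6-dienal; 8 methyl isobutyrate
Product: 9 methyl (6E)-3-hydroxy-2,2,6,8-tetramethylnona-6,8-dienoate (racemic)
Conditions: LiN(i-Pr)2, THF, −78 °C; then 7; aq. NH4Cl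
Reagents that add atoms: none
Why: Aldol addition of the lithium ester enolate should form the C3–C4 bond and quaternary C4 in one operation; the carbinol centre forms as a racemate and is erased in step 6.

Step 5
Reactants: 9 methyl (6E)-3-hydroxy-2,2,6,8-tetramethylnona-6,8-dienoate
Product: 10 (6E)-2,2,6,8-tetramethylnona-6,8-diene-1,3-diol (racemic)
Conditions: LiAlH4, THF, 0 °C
Reagents that add atoms: none
Why: Hydride reduction of the hindered ester to the primary alcohol is routine and leaves the isolated diene untouched.

Step 6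
Reactants: 10 (6E)-2,2,6,8-tetramethylnona-6,8-diene-1,3-diol
Product: 11 (6E)-2,2,6,8-tetramethyl-3-oxonona-6,8-dienal
Conditions: Dess–Martin periodinane (2.5 equiv), NaHCO3, CH2Cl2, 0 °C → rt
Reagents that add atoms: none
Why: Dess–Martin oxidation of both hydroxyls under buffered, non-acidic conditions should give the keto aldehyde, which cannot enolise between the carbonyls because C4 is quaternary.

Step 7
Reactants: 11 (6E)-2,2,6,8-tetramethyl-3-oxonona-6,8-dienal; 12 (triphenylphosphoranylidene)acetaldehyde
Product: 13 (2E,8E)-4,4,8,10-tetramethyl-5-oxoundeca-2,8,10-trienal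
Conditions: PhMe, 60 °C
Reagents that add atoms: none
Why: Wittig olefination with the stabilised ylide should react only at the aldehyde (the ketone next to the quaternary carbon is inert) and give the (E)-enal, at a temperature kept low enough to avoid thermal cycloaddition.

Step 8
Reactants: 13 (2E,8E)-4,4,8,10-tetramethyl-5-oxoundeca-2,8,10-trienal
Product: 16 (1R,4aS,8aS)-3,4a,8,8-tetramethyl-7-oxo-1,2,4a,5,6,7,8,8a-octahydronaphthalene-1-carbaldehyde, via trienyl iminium ion 14 (not isolated), via cycloadduct iminium ion 15 (not isolated)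
Conditions: (2R,5R)-5-benzyl-2-tert-butyl-3-methylimidazolidin-4-one trifluoroacetate (20 mol %), MeCN–H2O 98:2, −10 °C → rt
Reagents that add atoms: none
Why: Proposed new method: condensation of the (E)-enal with the amine salt gives an (E)-iminium ion whose lowered LUMO should let the tethered 2,4-dimethylpenta-1,3-dienyl unit add across C5=C6 in a concerted, asynchronous [4+2] cycloaddition that forms C5–C10 and C6–C7, after which hydrolysis releases aldehyde 16 and the amine; the closest known reaction type is the imidazolidinone-catalysed intramolecular Diels–Alder reaction of (E,E)-deca-2,7,9-trienals to trans-fused bicyclic aldehydes, not yet shown for a diene terminus that becomes quaternary or for a β-carbon next to a gem-dimethyl group. Ring B closes as the six-membered cycloadduct ring with its olefin at C8=C9, and ring A closes as the tether ring of a type 1 intramolecular Diels–Alder reaction, the four-atom C1–C4 tether adopting a chair with the new C5–C10 bond as ring fusion. C5 is set by the catalyst, whose benzyl group covers one face of the iminium π system so that the diene adds to the open face (5S with the (2R,5R) salt). C6 follows from suprafacial addition to the (E)-enal (formyl syn to H5), and C10 from the endo orientation of the iminium over the (E)-configured C9=C10 terminus, which places the C10 methyl anti to H5. The step needs endo over exo closure and one enantioface: the (E)-enal, the olefin geometry fixed in step 2 and the chair tether should secure the first and the catalyst the second, while quaternary C4 rules out dienamine formation and the hindered C3 ketone should not condense with the amine.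

Step 9
Reactants: 16 (1R,4aS,8aS)-3,4a,8,8-tetramethyl-7-oxo-1,2,4a,5,6,7,8,8a-octahydronaphthalene-1-carbaldehyde
Product: 17 (4aS,8aS)-1,1,4a,6-tetramethyl-3,4,4a,7,8,8a-hexahydronaphthalen-2(1H)-one
Conditions: RhCl(PPh3)3 (1.1 equiv), PhCN, 130 °C
Reagents that add atoms: none
Why: Tsuji–Wilkinson decarbonylation (oxidative addition of monovalent rhodium into the formyl C–H bond, CO migration to the metal, C–H reductive elimination) should remove the activating group; C6 becomes CH2 and C5 and C10 are not touched.

Step 10
Reactants: 17 (4aS,8aS)-1,1,4a,6-tetramethyl-3,4,4a,7,8,8a-hexahydronaphthalen-2(1H)-one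
Product: 18 (2S,4aS,8aS)-1,1,4a,6-tetramethyl-1,2,3,4,4a,7,8,8a-octahydronaphthalen-2-ol
Conditions: LiBH(s-Bu)3, THF, −78 → 0 °C; NaOH, H2O2
Reagents that add atoms: none
Why: The bulky trialkylborohydride should attack the C3 carbonyl next to the gem-dimethyl carbon from the equatorial direction, giving the axial alcohol (OH on the face of H5, anti to the C10 methyl).

Step 11
Reactants: 18 (2S,4aS,8aS)-1,1,4a,6-tetramethyl-1,2,3,4,4a,7,8,8a-octahydronaphthalen-2-ol
Product: 20 (2S,4aS,7S,8aS)-1,1,4a,6-tetramethyl-1,2,3,4,4a,7,8,8a-octahydronaphthalene-2,7-diol, via allylic seleninic acid 19 (not isolated)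
Conditions: SeO2 (0.5 equiv), t-BuOOH (2 equiv), CH2Cl2, rt
Reagents that add atoms: selenium dioxide, O=[Se]=O; tert-butyl hydroperoxide, CC(C)(C)OO
Why: SeO2 allylic hydroxylation (ene reaction, then [2,3]-sigmatropic shift) should bond selenium to C9 on the face anti to the C10 methyl with transfer of the pseudoaxial ring hydrogen at C7, and the [2,3] shift returns oxygen to C7 on the same face, so the olefin stays at C8=C9 and the new hydroxyl is pseudoaxial and anti to the C10 methyl.

Step 12
Reactants: 20 (2S,4aS,7S,8aS)-1,1,4a,6-tetramethyl-1,2,3,4,4a,7,8,8a-octahydronaphthalene-2,7-diol; 21 tributyl(iodomethyl)stannane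
Product: 22 (2S,4aS,7S,8aS)-1,1,4a,6-tetramethyl-7-[(tributylstannyl)methoxy]-1,2,3,4,4a,7,8,8a-octahydronaphthalen-2-ol
Conditions: KH (1.2 equiv), THF, 0 °C; then Bu3SnCH2I (1.1 equiv), 0 °C → rt
Reagents that add atoms: none
Why: Williamson etherification should take place at the allylic C7 alkoxide, because the axial C3 hydroxyl is neopentylic (flanked by the C4 gem-dimethyl group) and is alkylated much more slowly.

Step 13
Reactants: 22 (2S,4aS,7S,8aS)-1,1,4a,6-tetramethyl-7-[(tributylstannyl)methoxy]-1,2,3,4,4a,7,8,8a-octahydronaphthalen-2-ol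
Product: 24 (2S,4aR,5S,8aS)-5-(hydroxymethyl)-1,1,4a,6-tetramethyl-1,2,3,4,4a,5,8,8a-octahydronaphthalen-2-ol, via lithiomethyl ether 23 (not isolated)
Conditions: n-BuLi (2.5 equiv), THF, −78 °C; aq. NH4Cl
Reagents that add atoms: none
Why: Wittig–Still [2,3]-sigmatropic rearrangement: tin–lithium exchange gives the α-alkoxy organolithium, which should pass the CH2O unit suprafacially from the pseudoaxial C7 oxygen to C9, setting C9 with C11 anti to the C10 methyl and moving the olefin to C7=C8.

Step 14
Reactants: 24 (2S,4aR,5S,8aS)-5-(hydroxymethyl)-1,1,4a,6-tetramethyl-1,2,3,4,4a,5,8,8a-octahydronaphthalen-2-ol; 25 scopoletin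
Product: 26 7-{[(1S,4aS,6S,8aR)-6-hydroxy-2,5,5,8a-tetramethyl-1,4,4a,5,6,7,8,8a-octahydronaphthalen-1-yl]methoxy}-6-methoxy-2H-chromen-2-one (CNP0218138.1)
Conditions: PPh3, i-PrO2CN=NCO2i-Pr (DIAD), THF, 0 °C → rt
Reagents that add atoms: none
Why: Mitsunobu etherification should activate the primary C11 alcohol in preference to the hindered axial C3 alcohol and let the acidic phenol of scopoletin displace it; no stereocentre is involved.

**Compound list**

1 | methacrolein (2-methylprop-2-enal) | CC(=C)C=O | starting material
2 | isopropenylmagnesium bromide | CC(=C)[Mg]Br | starting material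
3 | 2,4-dimethylpenta-1,4-dien-3-ol | CC(=C)C(O)C(C)=C | intermediate
4 | triethyl orthoacetate | CCOC(C)(OCC)OCC | starting material
5 | 3-[(1-ethoxyethenyl)oxy]-2,4-dimethylpenta-1,4-diene (mixed ketene acetal, not isolated) | C=C(OCC)OC(C(C)=C)C(C)=C | intermediate
6 | ethyl (4E)-4,6-dimethylhepta-4,6-dienoate | CCOC(=O)CC/C(C)=C/C(C)=C | intermediate
7 | (4E)-4,6-dimethylhepta-4,6-dienal | O=CCC/C(C)=C/C(C)=C | intermediate
8 | methyl isobutyrate (methyl 2-methylpropanoate) | COC(=O)C(C)C | starting material
9 | methyl (6E)-3-hydroxy-2,2,6,8-tetramethylnona-6,8-dienoate (racemic) | COC(=O)C(C)(C)C(O)CC/C(C)=C/C(C)=C | intermediate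
10 | (6E)-2,2,6,8-tetramethylnona-6,8-diene-1,3-diol (racemic) | OCC(C)(C)C(O)CC/C(C)=C/C(C)=C | intermediate
11 | (6E)-2,2,6,8-tetramethyl-3-oxonona-6,8-dienal | O=CC(C)(C)C(=O)CC/C(C)=C/C(C)=C | intermediate
12 | (triphenylphosphoranylidene)acetaldehyde | O=CC=P(c1ccccc1)(c1ccccc1)c1ccccc1 | starting material
13 | (2E,8E)-4,4,8,10-tetramethyl-5-oxoundeca-2,8,10-trienal | O=C/C=C/C(C)(C)C(=O)CC/C(C)=C/C(C)=C | intermediate
14 | (E)-iminium trifluoroacetate of 13 with (2R,5R)-5-benzyl-2-tert-butyl-3-methylimidazolidin-4-one (trienyl iminium ion, not isolated) | CN1[C@@H]([N+](=C/C=C/C(C)(C)C(=O)CC/C(C)=C/C(C)=C)[C@H](Cc2ccccc2)C1=O)C(C)(C)C.[O-]C(=O)C(F)(F)F | intermediate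
15 | iminium trifluoroacetate of 16 with the same amine (cycloadduct iminium ion, not isolated) | CN1[C@@H]([N+](=C[C@@H]2CC(C)=C[C@]3(C)CCC(=O)C(C)(C)[C@@H]23)[C@H](Cc4ccccc4)C1=O)C(C)(C)C.[O-]C(=O)C(F)(F)F | intermediate
16 | (1R,4aS,8aS)-3,4a,8,8-tetramethyl-7-oxo-1,2,4a,5,6,7,8,8a-octahydronaphthalene-1-carbaldehyde (decalin numbering 5S,6R,10S: C3 ketone, C6 formyl syn to H5, olefin C8=C9, H5 anti to the C10 methyl) | O=C[C@@H]1CC(C)=C[C@]2(C)CCC(=O)C(C)(C)[C@@H]12 | intermediate
17 | (4aS,8aS)-1,1,4a,6-tetramethyl-3,4,4a,7,8,8a-hexahydronaphthalen-2(1H)-one | C1CC(C)=C[C@]2(C)CCC(=O)C(C)(C)[C@@H]12 | intermediate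
18 | (2S,4aS,8aS)-1,1,4a,6-tetramethyl-1,2,3,4,4a,7,8,8a-octahydronaphthalen-2-ol (axial C3–OH) | C1CC(C)=C[C@]2(C)CC[C@H](O)C(C)(C)[C@@H]12 | intermediate
19 | (1S,4aR,6S,8aR)-6-hydroxy-2,5,5,8a-tetramethyl-1,4,4a,5,6,7,8,8a-octahydronaphthalene-1-seleninic acid (Se on C9 anti to the C10 methyl, olefin C7=C8, not isolated) | O[Se](=O)[C@H]1C(C)=CC[C@@H]2C(C)(C)[C@@H](O)CC[C@]21C | intermediate
20 | (2S,4aS,7S,8aS)-1,1,4a,6-tetramethyl-1,2,3,4,4a,7,8,8a-octahydronaphthalene-2,7-diol (C7–OH anti to the C10 methyl) | C1[C@H](O)C(C)=C[C@]2(C)CC[C@H](O)C(C)(C)[C@@H]12 | intermediate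
21 | tributyl(iodomethyl)stannane | CCCC[Sn](CCCC)(CCCC)CI | starting material
22 | (2S,4aS,7S,8aS)-1,1,4a,6-tetramethyl-7-[(tributylstannyl)methoxy]-1,2,3,4,4a,7,8,8a-octahydronaphthalen-2-ol | C1[C@H](OC[Sn](CCCC)(CCCC)CCCC)C(C)=C[C@]2(C)CC[C@H](O)C(C)(C)[C@@H]12 | intermediate
23 | lithium alkoxide of 22 carrying LiCH2O on C7 (lithiomethyl ether, not isolated) | C1[C@H](OC[Li])C(C)=C[C@]2(C)CC[C@H](O[Li])C(C)(C)[C@@H]12 | intermediate
24 | (2S,4aR,5S,8aS)-5-(hydroxymethyl)-1,1,4a,6-tetramethyl-1,2,3,4,4a,5,8,8a-octahydronaphthalen-2-ol (C11 anti to the C10 methyl, olefin C7=C8) | OC[C@H]1C(C)=CC[C@@H]2C(C)(C)[C@@H](O)CC[C@]21C | intermediate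
25 | scopoletin (7-hydroxy-6-methoxy-2H-chromen-2-one) | COc1cc2ccc(=O)oc2cc1O | starting material
26 | 7-{[(1S,4aS,6S,8aR)-6-hydroxy-2,5,5,8a-tetramethyl-1,4,4a,5,6,7,8,8a-octahydronaphthalen-1-yl]methoxy}-6-methoxy-2H-chromen-2-one (CNP0218138.1) | COc1cc2ccc(=O)oc2cc1OC[C@H]1C(C)=CC[C@@H]2C(C)(C)[C@@H](O)CC[C@]21C | target

**Step count and risks**

Total step count: 14. Longest linear sequence: 14 steps (1 → 26).

Steps most likely to fail:

Step 8 (Proposed new method). Bond formation between C5, next to the gem-dimethyl carbon, and the fully substituted diene terminus C10 may be slow. Acid-induced decomposition of the diene, the uncatalysed racemic cycloaddition or exo closure could then take over. Fallback (known chemistry: auxiliary-controlled Lewis acid cycloaddition in place of amine catalysis): setting out from keto aldehyde 11, a Horner–Wadsworth–Emmons reaction with diethyl {2-[(4R)-4-benzyl-2-oxo-1,3-oxazolidin-3-yl]-2-oxoethyl}phosphonate (LiCl, i-Pr2NEt, MeCN) would give the (E)-N-enoyl oxazolidinone, trienimide F1. Me2AlCl (CH2Cl2, −30 °C) should bring about the endo intramolecular Diels–Alder reaction on the face of the chelated enoyl group away from the benzyl substituent, giving the imide cycloadduct F2. LiSEt (THF, 0 °C) would release the auxiliary and give the S-ethyl thioester F3, and a Fukuyama reduction (Et3SiH, Pd/C, acetone) would return to the route at aldehyde 16.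

Step 11. The ene step at C9, next to quaternary C10, may be slow, so that oxidation at the C8 methyl group or over-oxidation to the enone prevails. Fallback (oxidation to the ketone level followed by hydride delivery, in place of direct hydroxylation): setting out from ketone 17, allylic oxidation with CrO3·3,5-dimethylpyrazole (CH2Cl2, −20 °C) would give the ene-dione F4. An excess of LiBH(s-Bu)3 (THF, −78 °C) should then reduce both carbonyl groups by 1,2-attack from the equatorial direction (conjugate delivery to neopentylic C9 being disfavoured), returning to the route at diol 20.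

Step 12. Chemoselectivity between the two secondary alkoxides may be lost, with alkylation at C3 or at both oxygens. Fallback (a [2,3] shift that only an allylic alcohol can undergo, in place of the tin route): setting out from diol 20, heating with N,N-dimethylformamide dimethyl acetal (xylene, 140 °C) should lead, through the alkoxy(dimethylamino)carbene of the allylic C7 oxygen, to the C9 N,N-dimethylcarboxamide F5 with the same suprafacial transfer and olefin shift. LiBHEt3 (THF, 0 °C → rt) would reduce the tertiary amide to the primary alcohol and return to the route at diol 24.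

**Further compounds**

F1 | step 8 | (4R)-4-benzyl-3-[(2E,8E)-4,4,8,10-tetramethyl-5-oxoundeca-2,8,10-trienoyl]-1,3-oxazolidin-2-one | O=C(/C=C/C(C)(C)C(=O)CC/C(C)=C/C(C)=C)N1[C@H](Cc2ccccc2)COC1=O
F2 | step 8 | (4R)-4-benzyl-3-{[(1R,4aS,8aS)-3,4a,8,8-tetramethyl-7-oxo-1,2,4a,5,6,7,8,8a-octahydronaphthalen-1-yl]carbonyl}-1,3-oxazolidin-2-one | O=C([C@@H]1CC(C)=C[C@]2(C)CCC(=O)C(C)(C)[C@@H]12)N1[C@H](Cc3ccccc3)COC1=O
F3 | step 8 | S-ethyl (1R,4aS,8aS)-3,4a,8,8-tetramethyl-7-oxo-1,2,4a,5,6,7,8,8a-octahydronaphthalene-1-carbothioate | CCSC(=O)[C@@H]1CC(C)=C[C@]2(C)CCC(=O)C(C)(C)[C@@H]12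
F4 | step 11 | (4aS,8aS)-3,4a,8,8-tetramethyl-4a,5,6,8a-tetrahydronaphthalene-2,7(1H,8H)-dione | C1C(=O)C(C)=C[C@]2(C)CCC(=O)C(C)(C)[C@@H]12
F5 | step 12 | (1S,4aS,6S,8aR)-6-hydroxy-N,N,2,5,5,8a-hexamethyl-1,4,4a,5,6,7,8,8a-octahydronaphthalene-1-carboxamide | CN(C)C(=O)[C@H]1C(C)=CC[C@@H]2C(C)(C)[C@@H](O)CC[C@]21C
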